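**Plan**
- The retrosynthesis first opens the furan ring of the benzofuran (O1, C2, C3, C3a, C7a) at O1–C2 and C3–C3a. C2 carries the whole chiral chain and C3 is unsubstituted, so C2 and C3 are the two carbons of a terminal alkyne, and O1, C3a and C7a come from 5-iodo-2,4-dihydroxyacetophenone.
- The alkyne is then cut between the carbinol carbon and its CH2 neighbour, giving an (R)-1-arylethyl carbamate and a primary alkyl boronic ester.
- Forward, the pyran ring of the chromene is made first from a bromophenol and 3-methylbut-2-enal. The side chain is then joined through boron, and the furan ring is closed last on the unprotected alkynol.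
- The methyl-bearing centre comes from the (S)-Roche ester, whose ester carbon becomes the alkyne. The carbinol centre is set by a CBS reduction and carried over stereospecifically in the boron 1,2-shift.

Key step: step 15

Remark: the tertiary alcohol sits on an ortho/para-dioxygenated aryl ring and is assumed to ionise easily in acid, so every operation on 21, 22 and 26 is kept basic or neutral.

**Step 1**
Reactants: 1 methyl (S)-3-hydroxy-2-methylpropanoate
Product: 2 methyl (S)-3-[(tert-butyldimethylsilyl)oxy]-2-methylpropanoate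
Conditions: TBSCl, imidazole, CH2Cl2, 0 °C → rt
Reagents that add atoms: tert-butyldimethylsilyl chloride, CC(C)(C)[Si](C)(C)Cl
Why: Imidazole-promoted O-silylation of a primary alcohol, which does not touch the α-stereocentre.

**Step 2**
Reactants: 2 methyl (S)-3-[(tert-butyldimethylsilyl)oxy]-2-methylpropanoate
Product: 3 (S)-3-[(tert-butyldimethylsilyl)oxy]-2-methylpropanal
Conditions: iBu2AlH (1.1 equiv), CH2Cl2, −78 °C; aq. potassium sodium tartrate
Reagents that add atoms: none
Why: Partial ester reduction through an aluminium hemiacetal that is stable at −78 °C; the aldehyde is used crude and cold so that the α-centre does not epimerise.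

**Step 3**
Reactants: 3 (S)-3-[(tert-butyldimethylsilyl)oxy]-2-methylpropanal
Product: 4 (R)-tert-butyl[(4,4-dibromo-2-methylbut-3-en-1-yl)oxy]dimethylsilane
Conditions: CBr4, PPh3, Zn, CH2Cl2, rt; then 3, 0 °C → rt
Reagents that add atoms: carbon tetrabromide, BrC(Br)(Br)Br
Why: Corey–Fuchs dibromoolefination (Wittig reaction of Ph3P=CBr2) under non-basic conditions, so the adjacent centre is retained; the descriptor changes only through CIP priorities.

**Step 4**
Reactants: 4 (R)-tert-butyl[(4,4-dibromo-2-methylbut-3-en-1-yl)oxy]dimethylsilane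
Product: 6 (R)-tert-butyldimethyl{[2-methyl-4-(triisopropylsilyl)but-3-yn-1-yl]oxy}silane, via lithium acetylide 5 (not isolated)
Conditions: n-BuLi (2.1 equiv), THF, −78 → 0 °C; then TIPSOTf, −78 °C → rt
Reagents that add atoms: triisopropylsilyl trifluoromethanesulfonate, CC(C)[Si](C(C)C)(C(C)C)OS(=O)(=O)C(F)(F)F
Why: Second stage of the Corey–Fuchs alkyne synthesis (bromine–lithium exchange and Fritsch–Buttenberg–Wiechell-type loss of bromide to the acetylide), followed by C-silylation with the silyl triflate.

**Step 5**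
Reactants: 6 (R)-tert-butyldimethyl{[2-methyl-4-(triisopropylsilyl)but-3-yn-1-yl]oxy}silane
Product: 7 (R)-2-methyl-4-(triisopropylsilyl)but-3-yn-1-ol
Conditions: camphorsulfonic acid (10 mol%), MeOH/CH2Cl2, 0 °C → rt
Reagents that add atoms: none
Why: Acid-catalysed methanolysis of a primary silyl ether, selective because the C(sp)–Si bond of the hindered silylalkyne is stable to mild acid.

**Step 6**
Reactants: 7 (R)-2-methyl-4-(triisopropylsilyl)but-3-yn-1-ol
Product: 8 (R)-(4-iodo-3-methylbut-1-yn-1-yl)triisopropylsilane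
Conditions: I2, PPh3, imidazole, CH2Cl2, 0 °C → rt
Reagents that add atoms: iodine, II
Why: Appel-type iodination by SN2 displacement of an alkoxyphosphonium ion at the primary carbon, which leaves the neighbouring stereocentre untouched.

**Step 7**
Reactants: 8 (R)-(4-iodo-3-methylbut-1-yn-1-yl)triisopropylsilane
Product: 10 (S)-triisopropyl[3-methyl-4-(4,4,5,5-tetramethyl-1,3,2-dioxaborolan-2-yl)but-1-yn-1-yl]silane, via primary alkyllithium 9 (not isolated)
Conditions: t-BuLi (2.1 equiv), Et2O, −78 °C; then 2-isopropoxy-4,4,5,5-tetramethyl-1,3,2-dioxaborolane, −78 °C → rt; aq. NH4Cl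
Reagents that add atoms: 2-isopropoxy-4,4,5,5-tetramethyl-1,3,2-dioxaborolane, CC(C)OB1OC(C)(C)C(C)(C)O1
Why: Iodine–lithium exchange of a primary iodide is fast at −78 °C and the alkyllithium is borylated by the alkoxyboronate (electrophilic borylation) before it can abstract the propargylic hydrogen.

**Step 8**
Reactants: 11 4-bromo-3-methoxyphenol; 12 3-methylbut-2-enal
Product: 13 6-bromo-7-methoxy-2,2-dimethyl-2H-chromene
Conditions: PhB(OH)2 (1 equiv), AcOH, toluene, reflux, Dean–Stark
Reagents that add atoms: none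
Why: Phenylboronic acid-templated ortho-hydroxyalkylation, loss of water to an ortho-quinone methide and oxa-6π electrocyclization (chromene annulation) should take place at the free ortho position para to the methoxy group, because the other ortho position lies between two oxygen substituents.

**Step 9**
Reactants: 13 6-bromo-7-methoxy-2,2-dimethyl-2H-chromene
Product: 15 1-(7-methoxy-2,2-dimethyl-2H-chromen-6-yl)ethan-1-one, via chromenyl aryllithium 14 (not isolated)
Conditions: n-BuLi, THF, −78 °C; then N-methoxy-N-methylacetamide, −78 → 0 °C; aq. NH4Cl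
Reagents that add atoms: N-methoxy-N-methylacetamide, CC(=O)N(C)OC
Why: Bromine–lithium exchange places the nucleophile at C6 without acid, and the Weinreb ketone synthesis stops at the ketone through its chelated tetrahedral adduct.

**Step 10**
Reactants: 15 1-(7-methoxy-2,2-dimethyl-2H-chromen-6-yl)ethan-1-one
Product: 16 (R)-1-(7-methoxy-2,2-dimethyl-2H-chromen-6-yl)ethan-1-ol
Conditions: (S)-2-methyl-CBS-oxazaborolidine (15 mol%), catecholborane (1.5 equiv), toluene, −78 → −40 °C; aq. NaOH
Reagents that add atoms: none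
Why: Corey–Bakshi–Shibata reduction, in which the (S)-oxazaborolidine binds the ketone with the aryl group as the large substituent and should deliver the (R)-carbinol as it does for acetophenone; catecholborane at low temperature does not hydroborate the chromene alkene.

**Step 11**
Reactants: 16 (R)-1-(7-methoxy-2,2-dimethyl-2H-chromen-6-yl)ethan-1-ol
Product: 17 (R)-1-(7-methoxy-2,2-dimethyl-2H-chromen-6-yl)ethyl N,N-diisopropylcarbamate
Conditions: NaH, iPr2NCOCl, THF, 0 °C → rt
Reagents that add atoms: N,N-diisopropylcarbamoyl chloride, CC(C)N(C(C)C)C(Cl)=O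
Why: O-Acylation of the sodium alkoxide by the carbamoyl chloride at room temperature involves no C–O cleavage, so the configuration is kept and the acid-labile benzylic alcohol never meets acid or heat.

**Step 12**
Reactants: 17 (R)-1-(7-methoxy-2,2-dimethyl-2H-chromen-6-yl)ethyl N,N-diisopropylcarbamate; 10 (S)-triisopropyl[3-methyl-4-(4,4,5,5-tetramethyl-1,3,2-dioxaborolan-2-yl)but-1-yn-1-yl]silane
Product: 21 (2S,4S)-2-(7-methoxy-2,2-dimethyl-2H-chromen-6-yl)-4-methyl-6-(triisopropylsilyl)hex-5-yn-2-ol, via lithiated carbamate 18 (not isolated), via boronate complex 19 (not isolated), via tertiary boronic ester 20 (not isolated)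
Conditions: s-BuLi (1.2 equiv), Et2O, −78 °C; then 10; MgBr2 in MeOH, −78 °C → rt; then NaOH, H2O2, THF/H2O, 0 °C → rt
Reagents that add atoms: hydrogen peroxide, OO
Why: In this lithiation–borylation the carbamate-directed α-deprotonation and the capture by the boronic ester both occur with retention, the alkyl group then shifts from boron to carbon anti to the departing carbamate (stereospecific 1,2-metallate rearrangement), and basic peroxide oxidises C–B to C–OH with retention, so the (R)-carbinol configuration of 17 is transferred to the (2S) quaternary centre; MgBr2/MeOH is added so that the boronate of this electron-rich aryl does not revert.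

**Step 13**
Reactants: 21 (2S,4S)-2-(7-methoxy-2,2-dimethyl-2H-chromen-6-yl)-4-methyl-6-(triisopropylsilyl)hex-5-yn-2-ol
Product: 22 (2S,4S)-2-(7-methoxy-2,2-dimethyl-2H-chromen-6-yl)-4-methylhex-5-yn-2-ol
Conditions: Bu4NF, THF, 0 °C → rt
Reagents that add atoms: none
Why: Fluoride-induced cleavage of the alkynyl C–Si bond under basic conditions, to which the tertiary benzylic alcohol and the chromene are inert.

**Step 14**
Reactants: 23 1-(2,4-dihydroxyphenyl)ethan-1-one
Product: 24 1-(2,4-dihydroxy-5-iodophenyl)ethan-1-one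
Conditions: ICl (1.0 equiv), AcOH, rt; recrystallisation
Reagents that add atoms: iodine monochloride, ICl
Why: Electrophilic aromatic iodination should occur at C5, para to the chelated 2-hydroxyl and ortho to the 4-hydroxyl, rather than at the more crowded C3 between the two hydroxyls; any 3-iodo isomer is to be removed by crystallisation.

**Step 15**
Reactants: 22 (2S,4S)-2-(7-methoxy-2,2-dimethyl-2H-chromen-6-yl)-4-methylhex-5-yn-2-ol; 24 1-(2,4-dihydroxy-5-iodophenyl)ethan-1-one
Product: 26 1-{6-hydroxy-2-[(2S,4S)-4-hydroxy-4-(7-methoxy-2,2-dimethyl-2H-chromen-6-yl)pentan-2-yl]-1-benzofuran-5-yl}ethan-1-one, via ortho-alkynylphenol 25 (not isolated)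
Conditions: PdCl2(PPh3)2 (5 mol%), CuI (10 mol%), Et3N, DMF, degassed, rt → 60 °C
Reagents that add atoms: none
Why: PdCl2(PPh3)2 is reduced in the flask to zerovalent palladium, which inserts into the C–I bond of 24; the copper acetylide formed from 22, CuI and Et3N transmetalates, and reductive elimination forms the C3–C3a bond to give alkynylphenol 25. The phenoxide next to the alkyne then adds anti across the triple bond activated by copper or divalent palladium, and protonolysis of the vinyl–metal bond completes O1–C2, so the furan ring closes in the 5-endo-dig mode. The closest known reaction type is the Sonogashira coupling of ortho-iodophenols with terminal alkynes followed by cycloisomerization in the same flask to 2-substituted benzofurans. No stereocentre is formed, and the two present ones are not at risk because Et3N at 60 °C neither isomerises the propargylic C–H to an allene nor ionises the tertiary alcohol. The step needs regio- and chemoselectivity: the iodine at C5 of 24 fixes the site of C–C bond formation, only the 4-hydroxyl lies ortho to the new alkyne while the 2-hydroxyl is remote and hydrogen-bonded to the acetyl group, and the amine deprotonates the phenol but not the hindered tertiary hydroxyl, so the competing 5-exo-dig attack by that oxygen is not expected. The chromene alkene is a hindered cis-disubstituted olefin and should not enter a Heck reaction under these mild conditions.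

**Compound list**
1 | methyl (S)-3-hydroxy-2-methylpropanoate (Roche ester) | COC(=O)[C@@H](C)CO | starting material
2 | methyl (S)-3-[(tert-butyldimethylsilyl)oxy]-2-methylpropanoate | COC(=O)[C@@H](C)CO[Si](C)(C)C(C)(C)C | intermediate
3 | (S)-3-[(tert-butyldimethylsilyl)oxy]-2-methylpropanal | O=C[C@@H](C)CO[Si](C)(C)C(C)(C)C | intermediate
4 | (R)-tert-butyl[(4,4-dibromo-2-methylbut-3-en-1-yl)oxy]dimethylsilane | BrC(Br)=C[C@@H](C)CO[Si](C)(C)C(C)(C)C | intermediate
5 | [(R)-4-[(tert-butyldimethylsilyl)oxy]-3-methylbut-1-yn-1-yl]lithium | [Li]C#C[C@@H](C)CO[Si](C)(C)C(C)(C)C | intermediate (not isolated)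
6 | (R)-tert-butyldimethyl{[2-methyl-4-(triisopropylsilyl)but-3-yn-1-yl]oxy}silane | CC(C)[Si](C(C)C)(C(C)C)C#C[C@@H](C)CO[Si](C)(C)C(C)(C)C | intermediate
7 | (R)-2-methyl-4-(triisopropylsilyl)but-3-yn-1-ol | CC(C)[Si](C(C)C)(C(C)C)C#C[C@@H](C)CO | intermediate
8 | (R)-(4-iodo-3-methylbut-1-yn-1-yl)triisopropylsilane | CC(C)[Si](C(C)C)(C(C)C)C#C[C@@H](C)CI | intermediate
9 | [(S)-2-methyl-4-(triisopropylsilyl)but-3-yn-1-yl]lithium | CC(C)[Si](C(C)C)(C(C)C)C#C[C@@H](C)C[Li] | intermediate (not isolated)
10 | (S)-triisopropyl[3-methyl-4-(4,4,5,5-tetramethyl-1,3,2-dioxaborolan-2-yl)but-1-yn-1-yl]silane | CC(C)[Si](C(C)C)(C(C)C)C#C[C@@H](C)CB1OC(C)(C)C(C)(C)O1 | intermediate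
11 | 4-bromo-3-methoxyphenol | COc1cc(O)ccc1Br | starting material
12 | 3-methylbut-2-enal | CC(C)=CC=O | starting material
13 | 6-bromo-7-methoxy-2,2-dimethyl-2H-chromene | COc1cc2c(cc1Br)C=CC(C)(C)O2 | intermediate
14 | (7-methoxy-2,2-dimethyl-2H-chromen-6-yl)lithium | COc1cc2c(cc1[Li])C=CC(C)(C)O2 | intermediate (not isolated)
15 | 1-(7-methoxy-2,2-dimethyl-2H-chromen-6-yl)ethan-1-one | COc1cc2c(cc1C(C)=O)C=CC(C)(C)O2 | intermediate
16 | (R)-1-(7-methoxy-2,2-dimethyl-2H-chromen-6-yl)ethan-1-ol | COc1cc2c(cc1[C@@H](C)O)C=CC(C)(C)O2 | intermediate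
17 | (R)-1-(7-methoxy-2,2-dimethyl-2H-chromen-6-yl)ethyl N,N-diisopropylcarbamate | COc1cc2c(cc1[C@@H](C)OC(=O)N(C(C)C)C(C)C)C=CC(C)(C)O2 | intermediate
18 | (R)-[1-(diisopropylcarbamoyloxy)-1-(7-methoxy-2,2-dimethyl-2H-chromen-6-yl)ethyl]lithium | COc1cc2c(cc1[C@@]([Li])(C)OC(=O)N(C(C)C)C(C)C)C=CC(C)(C)O2 | intermediate (not isolated)
19 | lithium [(R)-1-(diisopropylcarbamoyloxy)-1-(7-methoxy-2,2-dimethyl-2H-chromen-6-yl)ethyl][(S)-2-methyl-4-(triisopropylsilyl)but-3-yn-1-yl](pinacolato)borate | COc1cc2c(cc1[C@@]([B-]3(C[C@H](C)C#C[Si](C(C)C)(C(C)C)C(C)C)OC(C)(C)C(C)(C)O3)(C)OC(=O)N(C(C)C)C(C)C)C=CC(C)(C)O2.[Li+] | intermediate (not isolated)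
20 | 2-[(2R,4S)-2-(7-methoxy-2,2-dimethyl-2H-chromen-6-yl)-4-methyl-6-(triisopropylsilyl)hex-5-yn-2-yl]-4,4,5,5-tetramethyl-1,3,2-dioxaborolane | COc1cc2c(cc1[C@@](C)(B3OC(C)(C)C(C)(C)O3)C[C@H](C)C#C[Si](C(C)C)(C(C)C)C(C)C)C=CC(C)(C)O2 | intermediate (not isolated)
21 | (2S,4S)-2-(7-methoxy-2,2-dimethyl-2H-chromen-6-yl)-4-methyl-6-(triisopropylsilyl)hex-5-yn-2-ol | COc1cc2c(cc1[C@@](C)(O)C[C@H](C)C#C[Si](C(C)C)(C(C)C)C(C)C)C=CC(C)(C)O2 | intermediate
22 | (2S,4S)-2-(7-methoxy-2,2-dimethyl-2H-chromen-6-yl)-4-methylhex-5-yn-2-ol | COc1cc2c(cc1[C@@](C)(O)C[C@H](C)C#C)C=CC(C)(C)O2 | intermediate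
23 | 1-(2,4-dihydroxyphenyl)ethan-1-one | CC(=O)c1ccc(O)cc1O | starting material
24 | 1-(2,4-dihydroxy-5-iodophenyl)ethan-1-one | CC(=O)c1cc(I)c(O)cc1O | intermediate
25 | 1-{2,4-dihydroxy-5-[(3S,5S)-5-hydroxy-5-(7-methoxy-2,2-dimethyl-2H-chromen-6-yl)-3-methylhex-1-yn-1-yl]phenyl}ethan-1-one | COc1cc2c(cc1[C@@](C)(O)C[C@H](C)C#Cc1cc(C(C)=O)c(O)cc1O)C=CC(C)(C)O2 | intermediate (not isolated)
26 | 1-{6-hydroxy-2-[(2S,4S)-4-hydroxy-4-(7-methoxy-2,2-dimethyl-2H-chromen-6-yl)pentan-2-yl]-1-benzofuran-5-yl}ethan-1-one | COc1cc2c(cc1[C@@](C)(O)C[C@H](C)c1cc3cc(C(C)=O)c(O)cc3o1)C=CC(C)(C)O2 | target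

**Totals**
Total step count: 15. Longest linear sequence: 10 steps (steps 1–7, 12, 13, 15).

**Steps most likely to fail**

Step 12. The ring position between the two ether oxygens may be lithiated in competition with the benzylic position. The boronate of this very electron-rich aryl may also revert or ionise before the 1,2-shift, which would erode the transfer of configuration. The fallback sets out from iodide 8 and ketone 15 and comes back to the route at 21. Iodide 8 would be converted as in step 7 into alkyllithium 9 (t-BuLi, Et2O, −78 °C) and transmetalated with anhydrous CeCl3 in THF to the organocerium reagent dichloro[(2R)-2-methyl-4-(triisopropylsilyl)but-3-yn-1-yl]cerium F1, which adds to the enolisable ketone 15 at −78 °C. Little 1,3-induction is expected, so 21 would form together with its C2 epimer (2R,4S)-2-(7-methoxy-2,2-dimethyl-2H-chromen-6-yl)-4-methyl-6-(triisopropylsilyl)hex-5-yn-2-ol F2, and the two would be separated by chromatography on base-washed silica.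

Step 15. Oxidative addition to the electron-rich, twice-deprotonated iodoresorcinol may be slow, which would let oxidative dimerisation of the alkyne take over, and the ring closure may stall at the alkynylphenol. The fallback sets out from 24 and 22 and comes back to the route at 25, which is closed to 26. Ketone 24 would be acetylated (Ac2O, pyridine) to 4-acetyl-6-iodo-1,3-phenylene diacetate F3, a more electron-poor iodide that should couple with 22 at room temperature (PdCl2(PPh3)2, CuI, Et3N, THF) to give 4-acetyl-6-[(3S,5S)-5-hydroxy-5-(7-methoxy-2,2-dimethyl-2H-chromen-6-yl)-3-methylhex-1-yn-1-yl]-1,3-phenylene diacetate F4. K2CO3 in MeOH would then remove both acetates to give 25, and CuI with Et3N in DMF at 80 °C would close the furan ring in a separate operation.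

Step 8. The bromine-deactivated phenol may condense slowly, and some annulation may occur at the crowded position between the two oxygens. The fallback sets out from 11 and comes back to the route at 13. Phenol 11 would be O-alkylated with 3-chloro-3-methylbut-1-yne (K2CO3, KI, CuCl2 cat., MeCN) to 1-bromo-2-methoxy-4-[(2-methylbut-3-yn-2-yl)oxy]benzene F5. Heating F5 in N,N-diethylaniline at 190 °C should give 13 by aromatic Claisen rearrangement, 1,5-hydrogen shift and oxa-6π electrocyclization.

**Further compounds**
F1 | step 12 | dichloro[(2R)-2-methyl-4-(triisopropylsilyl)but-3-yn-1-yl]cerium | Cl[Ce](Cl)C[C@H](C)C#C[Si](C(C)C)(C(C)C)C(C)C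
F2 | step 12 | (2R,4S)-2-(7-methoxy-2,2-dimethyl-2H-chromen-6-yl)-4-methyl-6-(triisopropylsilyl)hex-5-yn-2-ol | COc1cc2c(cc1[C@](C)(O)C[C@H](C)C#C[Si](C(C)C)(C(C)C)C(C)C)C=CC(C)(C)O2
F3 | step 15 | 4-acetyl-6-iodo-1,3-phenylene diacetate | CC(=O)Oc1cc(OC(C)=O)c(C(C)=O)cc1I
F4 | step 15 | 4-acetyl-6-[(3S,5S)-5-hydroxy-5-(7-methoxy-2,2-dimethyl-2H-chromen-6-yl)-3-methylhex-1-yn-1-yl]-1,3-phenylene diacetate | COc1cc2c(cc1[C@@](C)(O)C[C@H](C)C#Cc1cc(C(C)=O)c(OC(C)=O)cc1OC(C)=O)C=CC(C)(C)O2
F5 | step 8 | 1-bromo-2-methoxy-4-[(2-methylbut-3-yn-2-yl)oxy]benzene | COc1cc(OC(C)(C)C#C)ccc1Br
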